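**Plan**

- Retrosynthetic cuts, last to first: the C(sp2)–C(sp2) bond between the Z-trisubstituted alkene and the diene of the side chain; the C2–C bond (from a C1–O acetal tether); the exocyclic C9=C bond (back to a C9 ketone); the C10–CH2 bond of the hydroxypropyl arm (from a C1–O acrylate tether); C5–C6 of ring B; the C10–C9 bond (epoxide opening).
- Forward: the chain is joined to C5 of a cyclopentenone by epoxide opening, ring B closes at C5–C6 by copper hydride reductive aldol, then C1, the C10 arm, the C2 unit, the C9 alkene and the triene follow in that order.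
- Stereocentres: the C9 carbinol (from the R epoxide) sets C5 and C6 in a chelated chair and is then oxidised away; the C6 hydroxyl delivers hydride to C1; tethers on the C1 oxygen deliver carbon to C10 and to C2.
- Alkene geometry: 1,4-hydroboration of an s-cis diene (tetrasubstituted C9=C), a lithium-chelated enol triflate coupled with retention (Z), and an (E)-stannane (E).
- Feature behind the key step: C1(–O)–C5–C6(–O) is an aldol array centred on the quaternary spiro carbon shared by ring A (C1–C5) and ring B (C5–C10). C5 can therefore be the α-carbon of a ring A enolate made only there by hydride addition to C4 of a C4=C5 enone, with C6 a methyl ketone four carbons out on the C5 side chain.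

Key step: step 5

Remark: the spiro[4.5]decane is numbered C1 (CHOH), C2 (side-chain carbon), C3, C4, C5 (spiro), C6 (C(CH3)OH), C7, C8, C9 (enal-bearing carbon), C10 (hydroxypropyl carbon), with ring A = C1–C5 and ring B = C5–C10; mixed-acetal carbons are carried as epimer mixtures that are erased in step 20, and the epoxide starting material is assumed to be bought as the single R enantiomer.

**Step 1**
Reactants: 1 2-bromocyclopent-2-en-1-one; 2 ethane-1,2-diol
Product: 3 6-bromo-1,4-dioxaspiro[4.4]non-6-ene
Conditions: TsOH·H2O (cat.), benzene, reflux, Dean–Stark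
Reagents that add atoms: none
Why: Acid-catalysed ketalisation with azeotropic removal of water masks the carbonyl so that the bromine-bearing carbon (the future C5) can be lithiated.

**Step 2**
Reactants: 3 6-bromo-1,4-dioxaspiro[4.4]non-6-ene; 4 (R)-2-(but-3-en-1-yl)oxirane
Product: 6 2-[(2R)-2-hydroxyhex-5-en-1-yl]cyclopent-2-en-1-one, via ketal alcohol 5 (not isolated)
Conditions: n-BuLi, THF, −78 °C; 4, BF3·OEt2, −78 °C; 1 M HCl, THF, rt
Reagents that add atoms: none
Why: Bromine–lithium exchange gives an α-lithio enone equivalent that opens the monosubstituted epoxide at its CH2 terminus under BF3 activation (SN2 epoxide opening, so the future C9 carbinol keeps the configuration of 4), and the allylic ketal is hydrolysed in the acidic work-up.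

**Step 3**
Reactants: 6 2-[(2R)-2-hydroxyhex-5-en-1-yl]cyclopent-2-en-1-one
Product: 7 2-[(2R)-2-(tert-butyldimethylsilyloxy)hex-5-en-1-yl]cyclopent-2-en-1-one
Conditions: TBSCl, imidazole, DMF, rt
Reagents that add atoms: tert-butyldimethylsilyl chloride, CC(C)(C)[Si](C)(C)Cl
Why: Silylation of the secondary alcohol keeps it from forming a cyclic hemiketal with the coming C6 ketone and turns C9 into the bulky control element of the key step.

**Step 4**
Reactants: 7 2-[(2R)-2-(tert-butyldimethylsilyloxy)hex-5-en-1-yl]cyclopent-2-en-1-one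
Product: 8 2-[(2R)-2-(tert-butyldimethylsilyloxy)-5-oxohexyl]cyclopent-2-en-1-one
Conditions: PdCl2 (10 mol %), CuCl (cat.), O2 (1 atm), DMF/H2O (7:1), rt
Reagents that add atoms: water, O
Why: Tsuji–Wacker oxidation converts the monosubstituted alkene into the methyl ketone with Markovnikov regioselectivity, the electron-poor trisubstituted enone alkene being inert to the palladium catalyst.

**Step 5**
Reactants: 8 2-[(2R)-2-(tert-butyldimethylsilyloxy)-5-oxohexyl]cyclopent-2-en-1-one
Product: 11 (5R,6S,9R)-9-(tert-butyldimethylsilyloxy)-6-hydroxy-6-methylspiro[4.5]decan-1-one, via copper enolate 9 (not isolated), via copper aldolate 10 (not isolated)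
Conditions: [(Ph3P)CuH]6 (0.25 equiv), toluene, −40 → 0 °C; aq. NH4Cl
Reagents that add atoms: none
Why: Monovalent copper hydride transfers hydride to C4 of the enone, and the copper enolate so formed, nucleophilic only at the fully substituted C5, adds to the tethered methyl ketone to form C5–C6; the closest known reaction type is the [(Ph3P)CuH]6-mediated reductive aldol cyclisation of enones carrying a pendant ketone. Ring B closes in a 6-(enolexo)-exo-trig aldol mode through a chair in which copper bridges the enolate and ketone oxygens. C5 and C6 are set relative to each other by this closed transition state: ring A holds the tether cis to the enolate oxygen, the ketone methyl sits equatorial, and the new hydroxyl therefore ends cis to C1 across ring B. The absolute sense comes from the C9 silyloxy group, which is equatorial in the favoured chair, whereas the alternative chair would place it 1,3-diaxial to C4. The step needs conjugate hydride delivery in preference to 1,2-reduction of either ketone and enolate formation at C5 rather than C2, and the soft copper hydride together with the position of the enone double bond should secure both.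

**Step 6**
Reactants: 11 (5R,6S,9R)-9-(tert-butyldimethylsilyloxy)-6-hydroxy-6-methylspiro[4.5]decan-1-one
Product: 13 (5R,6S,9R)-9-(tert-butyldimethylsilyloxy)-6-hydroxy-6-methylspiro[4.5]dec-2-en-1-one, via bis(trimethylsilyl) enol ether 12 (not isolated)
Conditions: TMSOTf, Et3N, CH2Cl2, 0 °C; Pd(OAc)2 (10 mol %), O2 (1 atm), DMSO, rt; 1 M HCl, THF, 0 °C
Reagents that add atoms: none
Why: Saegusa–Ito dehydrogenation, in which soft enolisation silylates the only enolisable position (C2 side) together with the tertiary hydroxyl, divalent palladium converts the silyl enol ether into the C2=C3 enone under dioxygen, and brief acid frees the C6 hydroxyl while the secondary silyl ether survives.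

**Step 7**
Reactants: 13 (5R,6S,9R)-9-(tert-butyldimethylsilyloxy)-6-hydroxy-6-methylspiro[4.5]dec-2-en-1-one
Product: 14 (1R,5S,6S,9R)-9-(tert-butyldimethylsilyloxy)-6-methylspiro[4.5]dec-2-ene-1,6-diol
Conditions: Me4NBH(OAc)3, MeCN/AcOH (1:1), −30 °C
Reagents that add atoms: none
Why: Hydroxyl-directed 1,2-reduction (Evans–Saksena type), in which the borohydride bound to the C6 oxygen delivers hydride intramolecularly to the face of the C1 carbonyl turned toward C6, so that the new C1 hydroxyl ends on the C10 face of ring A (1R).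

**Step 8**
Reactants: 14 (1R,5S,6S,9R)-9-(tert-butyldimethylsilyloxy)-6-methylspiro[4.5]dec-2-ene-1,6-diol
Product: 15 (1R,5S,6S,9R)-9-(tert-butyldimethylsilyloxy)-6-hydroxy-6-methylspiro[4.5]dec-2-en-1-yl prop-2-enoate
Conditions: acryloyl chloride, i-Pr2NEt, CH2Cl2, −20 °C
Reagents that add atoms: acryloyl chloride, C=CC(=O)Cl
Why: O-acylation of the secondary allylic alcohol, which reacts far faster than the hindered tertiary C6 hydroxyl, attaches the three carbons of the C10 arm to the C1 oxygen as a tether.

**Step 9**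
Reactants: 15 (1R,5S,6S,9R)-9-(tert-butyldimethylsilyloxy)-6-hydroxy-6-methylspiro[4.5]dec-2-en-1-yl prop-2-enoate
Product: 16 (1R,5S,6S,9R)-6,9-dihydroxy-6-methylspiro[4.5]dec-2-en-1-yl prop-2-enoate
Conditions: HF·pyridine, THF, 0 °C → rt
Reagents that add atoms: none
Why: Fluoride-mediated desilylation cleaves the secondary silyl ether without touching the acrylate or the tertiary alcohol.

**Step 10**
Reactants: 16 (1R,5S,6S,9R)-6,9-dihydroxy-6-methylspiro[4.5]dec-2-en-1-yl prop-2-enoate
Product: 17 (1R,5S,6S)-6-hydroxy-6-methyl-9-oxospiro[4.5]dec-2-en-1-yl prop-2-enoate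
Conditions: Dess–Martin periodinane, NaHCO3, CH2Cl2, rt
Reagents that add atoms: none
Why: Dess–Martin oxidation of the only secondary alcohol gives the C9 ketone under neutral conditions, deliberately erasing the C9 stereocentre once it has set C5 and C6.

**Step 11**
Reactants: 17 (1R,5S,6S)-6-hydroxy-6-methyl-9-oxospiro[4.5]dec-2-en-1-yl prop-2-enoate
Product: 18 keto lactone (seven-membered ring C1–O–C(=O)–CH2–CH2–C10; C10–CH2 cis to C1 across ring B; C9 ketone)
Conditions: KOt-Bu (0.3 equiv), t-BuOH/THF (1:10), 0 °C, 2 mM; AcOH quench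
Reagents that add atoms: none
Why: Intramolecular Michael addition under reversible enolisation, in which only the C9=C10 enolate can reach the acrylate (seven-membered lactone, whereas the C8 enolate would need a nine-membered ring) and the C1–O tether can reach only the enolate lobe on the C1 side of ring B, so that the new C10–C bond should form cis to C1 under kinetic control, with catalytic base, low temperature and dilution limiting epimerisation and intermolecular addition.

**Step 12**
Reactants: 18 keto lactone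
Product: 19 enol triflate lactone (18 with C9=O replaced by C8=C9–OTf)
Conditions: KN(SiMe3)2 (2.2 equiv), THF, −78 °C; PhNTf2
Reagents that add atoms: N-phenylbis(trifluoromethanesulfonimide), O=S(=O)(N(c1ccccc1)S(=O)(=O)C(F)(F)F)C(F)(F)F
Why: Kinetic deprotonation at the unhindered C8 methylene (the tertiary C10–H next to the quaternary C5 is far slower) and O-triflation of the potassium enolate give the C8=C9 enol triflate, which also protects C10 against epimerisation.

**Step 13**
Reactants: 19 enol triflate lactone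
Product: 20 (1R,5S,6S,10S)-1,6-dihydroxy-10-(3-hydroxypropyl)-6-methylspiro[4.5]deca-2,8-dien-9-yl trifluoromethanesulfonate
Conditions: LiBH4, THF/MeOH, 0 °C → rt
Reagents that add atoms: none
Why: Borohydride reduction of the lactone to the diol releases the 3-hydroxypropyl arm and the C1 hydroxyl, the enol triflate and the ring A alkene being inert to LiBH4.

**Step 14**
Reactants: 20 triflate triol
Product: 21 (1R,5S,6S,10S)-10-[3-(tert-butyldiphenylsilyloxy)propyl]-1,6-dihydroxy-6-methylspiro[4.5]deca-2,8-dien-9-yl trifluoromethanesulfonate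
Conditions: TBDPSCl (1.1 equiv), imidazole, CH2Cl2, 0 °C
Reagents that add atoms: tert-butyl(chloro)diphenylsilane, CC(C)(C)[Si](Cl)(c1ccccc1)c1ccccc1
Why: Selective silylation of the primary alcohol with a bulky chlorosilane, the neopentyl-type secondary C1 hydroxyl and the tertiary C6 hydroxyl reacting much more slowly.

**Step 15**
Reactants: 21 arm-protected triflate diol
Product: 22 bromoacetal (21 with C1–O–CH(OEt)–CH2Br)
Conditions: ethyl vinyl ether, NBS, CH2Cl2, −40 °C
Reagents that add atoms: ethyl vinyl ether, C=COCC; N-bromosuccinimide, O=C1CCC(=O)N1Br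
Why: Bromoacetalisation (bromoetherification of the vinyl ether by the allylic C1 hydroxyl) installs the two-carbon radical tether, the tertiary C6 hydroxyl being too hindered to compete at low temperature and the electron-poor enol triflate inert to the bromonium source.

**Step 16**
Reactants: 22 bromoacetal
Product: 23 cis-fused acetal (2-ethoxytetrahydrofuran ring O(C1)–CH(OEt)–CH2–C2 on the C10 face of ring A; ring B as in 21)
Conditions: Bu3SnH, AIBN (cat.), benzene, 80 °C, slow addition
Reagents that add atoms: none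
Why: Ueno–Stork radical cyclisation, in which the primary radical adds 5-exo-trig to C2 of the ring A alkene and the C3 radical is reduced by the stannane; since the five-membered acetal can only be cis-fused, the new C2–C bond is cis to the C1 oxygen (C2 set by the tether).

**Step 17**
Reactants: 23 cis-fused acetal
Product: 24 diene (23 with isopropenyl in place of OTf: C8=C9–C(CH3)=CH2)
Conditions: tributyl(prop-1-en-2-yl)stannane, Pd(PPh3)4 (5 mol %), LiCl, THF, 60 °C
Reagents that add atoms: tributyl(prop-1-en-2-yl)stannane, CCCC[Sn](CCCC)(CCCC)C(C)=C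
Why: Stille coupling of the enol triflate with the isopropenylstannane under zerovalent palladium forms the C9–C bond and gives the 1,3-diene without base.

**Step 18**
Reactants: 24 diene
Product: 26 exocyclic allylic alcohol (C8H2; C9=C(CH3)CH2OH with CH2OH cis to C8), via allylboronate 25 (not isolated)
Conditions: Ni(cod)2 (5 mol %), PCy3 (5 mol %), HBpin, toluene, rt; H2O2, pH 7 phosphate buffer, THF, 0 °C
Reagents that add atoms: hydrogen peroxide, OO
Why: Nickel-catalysed 1,4-hydroboration of the 1,3-diene followed by oxidation, in which zerovalent nickel binds the diene in its s-cis form and hydrogen is expected at the ring terminus C8 and boron at the unsubstituted CH2 terminus, so that the two termini end cis on the new tetrasubstituted C9=C bond (CH2OH cis to C8 and CH3 cis to C10, as in the target).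

**Step 19**
Reactants: 26 exocyclic allylic alcohol
Product: 27 bis(silyl ether) (26 with CH2O–TBDPS)
Conditions: TBDPSCl, imidazole, CH2Cl2, rt
Reagents that add atoms: tert-butyl(chloro)diphenylsilane, CC(C)(C)[Si](Cl)(c1ccccc1)c1ccccc1
Why: Silylation of the primary allylic alcohol protects it against the acidic oxidant of step 20 and the bases of steps 21 and 22.

**Step 20**
Reactants: 27 bis(silyl ether)
Product: 28 γ-lactone (27 with C=O in place of CH(OEt))
Conditions: CrO3, H2SO4, H2O, acetone, 0 °C
Reagents that add atoms: water, O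
Why: Jones oxidation hydrolyses the cyclic ethyl acetal to the lactol and oxidises it in the same flask to the γ-lactone, the bulky silyl ethers, the tertiary alcohol and the tetrasubstituted alkene being expected to survive brief exposure at 0 °C.

**Step 21**
Reactants: 28 γ-lactone
Product: 29 α-(hydroxymethylene) lactone (enol form of the α-formyl lactone)
Conditions: LiN(i-Pr)2 (2.2 equiv), THF, −78 °C; HCO2Et, −78 → 0 °C
Reagents that add atoms: ethyl formate, CCOC=O
Why: Claisen condensation of the lactone enolate with ethyl formate places the future alkene carbon on the lactone α-carbon, the product resting as its enol.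

**Step 22**
Reactants: 29 α-(hydroxymethylene) lactone
Product: 30 (Z)-enol triflate (OTf cis to the lactone C=O)
Conditions: LiN(SiMe3)2 (2.1 equiv), THF, −78 °C; PhNTf2, −78 → 0 °C
Reagents that add atoms: N-phenylbis(trifluoromethanesulfonimide), O=S(=O)(N(c1ccccc1)S(=O)(=O)C(F)(F)F)C(F)(F)F
Why: O-triflation of the lithium enolate, which is held U-shaped by chelation of lithium between the enolate and lactone oxygens, is expected to give the enol triflate with OTf cis to the lactone carbonyl.

**Step 23**
Reactants: 31 6-methylhept-5-en-2-one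
Product: 32 6-methylhepta-1,5-dien-2-yl trifluoromethanesulfonate
Conditions: LiN(i-Pr)2, THF, −78 °C; PhNTf2
Reagents that add atoms: N-phenylbis(trifluoromethanesulfonimide), O=S(=O)(N(c1ccccc1)S(=O)(=O)C(F)(F)F)C(F)(F)F
Why: Kinetic deprotonation of the methyl ketone at CH3 and O-triflation (enol triflate formation) give the 2-triflyloxy-1-alkene.

**Step 24**
Reactants: 32 6-methylhepta-1,5-dien-2-yl trifluoromethanesulfonate; 33 (E)-1,2-bis(tributylstannyl)ethene
Product: 34 tributyl[(1E)-7-methyl-3-methylideneocta-1,6-dien-1-yl]stannane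
Conditions: 33 (3 equiv), Pd(PPh3)4 (5 mol %), LiCl, THF, 60 °C
Reagents that add atoms: none
Why: Stille coupling with an excess of the bis(stannyl)ethene transfers one stannylvinyl group with retention, giving the (E)-dienylstannane.

**Step 25**
Reactants: 30 (Z)-enol triflate; 34 tributyl[(1E)-7-methyl-3-methylideneocta-1,6-dien-1-yl]stannane
Product: 35 (Z)-alkylidene lactone (30 with the (1E)-7-methyl-3-methylideneocta-1,6-dien-1-yl group in place of OTf)
Conditions: Pd2(dba)3 (2.5 mol %), AsPh3, CuI, LiCl, DMF, rt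
Reagents that add atoms: none
Why: Stille coupling of the enol triflate with the dienylstannane proceeds with retention at both partners and so fixes the Z trisubstituted and E disubstituted alkenes of the side chain.

**Step 26**
Reactants: 35 (Z)-alkylidene lactone
Product: 36 diol (lactone opened to C1–OH and allylic CH2OH; both silyl ethers intact)
Conditions: i-Bu2AlH (5 equiv), CH2Cl2, −78 → 0 °C
Reagents that add atoms: none
Why: Hydride reduction of the α-alkylidene lactone by 1,2-addition through the lactol turns the lactone carbonyl into the allylic CH2OH and frees the C1 hydroxyl without touching the alkene geometry.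

**Step 27**
Reactants: 36 diol
Product: 37 allylic monoacetate
Conditions: Ac2O (1.1 equiv), 2,4,6-collidine, CH2Cl2, −20 °C
Reagents that add atoms: acetic anhydride, CC(=O)OC(C)=O
Why: Selective acetylation of the unhindered primary allylic alcohol with one equivalent of anhydride and a weak hindered base, the neopentyl-type secondary and the tertiary hydroxyls being much slower.

**Step 28**
Reactants: 37 allylic monoacetate
Product: 38 tetraol monoacetate (target with CH2OH in place of CHO)
Conditions: HF·pyridine, pyridine, THF, 0 °C → rt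
Reagents that add atoms: none
Why: Buffered fluoride desilylation removes both silyl ethers while the allylic acetate and the triene survive.

**Step 29**
Reactants: 38 tetraol monoacetate
Product: 39 CNP0204268.1
Conditions: MnO2, CH2Cl2, rt
Reagents that add atoms: none
Why: Allylic oxidation with MnO2 converts only the allylic primary alcohol into the enal, leaving the saturated primary, the homoallylic secondary and the tertiary alcohols untouched and the alkene geometry unchanged.

**Compound list**

1 | 2-bromocyclopent-2-en-1-one | O=C1CCC=C1Br | starting material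
2 | ethane-1,2-diol | OCCO | starting material
3 | 6-bromo-1,4-dioxaspiro[4.4]non-6-ene | BrC1=CCCC12OCCO2 | intermediate
4 | (R)-2-(but-3-en-1-yl)oxirane | C=CCC[C@@H]1CO1 | starting material
5 | ketal alcohol, (2R)-1-(1,4-dioxaspiro[4.4]non-6-en-6-yl)hex-5-en-2-ol | C=CCC[C@@H](O)CC1=CCCC12OCCO2 | intermediate
6 | 2-[(2R)-2-hydroxyhex-5-en-1-yl]cyclopent-2-en-1-one | O=C1CCC=C1C[C@H](O)CCC=C | intermediate
7 | 2-[(2R)-2-(tert-butyldimethylsilyloxy)hex-5-en-1-yl]cyclopent-2-en-1-one | O=C1CCC=C1C[C@H](O[Si](C)(C)C(C)(C)C)CCC=C | intermediate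
8 | 2-[(2R)-2-(tert-butyldimethylsilyloxy)-5-oxohexyl]cyclopent-2-en-1-one | O=C1CCC=C1C[C@H](O[Si](C)(C)C(C)(C)C)CCC(C)=O | intermediate
9 | copper enolate of 8 (Cu on the C1 oxygen, C1=C5, C4 reduced) | [Cu]OC1=C(C[C@H](O[Si](C)(C)C(C)(C)C)CCC(C)=O)CCC1 | intermediate
10 | copper aldolate (11 with Cu on the C6 oxygen) | C1CC[C@]2(C[C@H](O[Si](C)(C)C(C)(C)C)CC[C@]2(C)O[Cu])C1=O | intermediate
11 | (5R,6S,9R)-9-(tert-butyldimethylsilyloxy)-6-hydroxy-6-methylspiro[4.5]decan-1-one | C1CC[C@]2(C[C@H](O[Si](C)(C)C(C)(C)C)CC[C@]2(C)O)C1=O | intermediate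
12 | bis(trimethylsilyl) enol ether (C1=C2 trimethylsilyl enol ether and C6 trimethylsilyl ether of 11) | C1=C(O[Si](C)(C)C)[C@@]2(C[C@H](O[Si](C)(C)C(C)(C)C)CC[C@]2(C)O[Si](C)(C)C)CC1 | intermediate
13 | (5R,6S,9R)-9-(tert-butyldimethylsilyloxy)-6-hydroxy-6-methylspiro[4.5]dec-2-en-1-one | C1=CC[C@]2(C[C@H](O[Si](C)(C)C(C)(C)C)CC[C@]2(C)O)C1=O | intermediate
14 | (1R,5S,6S,9R)-9-(tert-butyldimethylsilyloxy)-6-methylspiro[4.5]dec-2-ene-1,6-diol | C1=CC[C@]2(C[C@H](O[Si](C)(C)C(C)(C)C)CC[C@]2(C)O)[C@@H]1O | intermediate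
15 | (1R,5S,6S,9R)-9-(tert-butyldimethylsilyloxy)-6-hydroxy-6-methylspiro[4.5]dec-2-en-1-yl prop-2-enoate | C1=CC[C@]2(C[C@H](O[Si](C)(C)C(C)(C)C)CC[C@]2(C)O)[C@@H]1OC(=O)C=C | intermediate
16 | (1R,5S,6S,9R)-6,9-dihydroxy-6-methylspiro[4.5]dec-2-en-1-yl prop-2-enoate | C1=CC[C@]2(C[C@H](O)CC[C@]2(C)O)[C@@H]1OC(=O)C=C | intermediate
17 | (1R,5S,6S)-6-hydroxy-6-methyl-9-oxospiro[4.5]dec-2-en-1-yl prop-2-enoate | C1=CC[C@]2(CC(=O)CC[C@]2(C)O)[C@@H]1OC(=O)C=C | intermediate
18 | keto lactone: seven-membered lactone C1–O–C(=O)–CH2–CH2–C10, C10–CH2 cis to C1 across ring B, C9 ketone, C6–OH, C2=C3 | C1=CC[C@]2([C@H](CCC(=O)O3)C(=O)CC[C@]2(C)O)[C@@H]13 | intermediate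
19 | enol triflate lactone: 18 with C8=C9–OTf in place of the C9 ketone | C1=CC[C@]2([C@H](CCC(=O)O3)C(OS(=O)(=O)C(F)(F)F)=CC[C@]2(C)O)[C@@H]13 | intermediate
20 | (1R,5S,6S,10S)-1,6-dihydroxy-10-(3-hydroxypropyl)-6-methylspiro[4.5]deca-2,8-dien-9-yl trifluoromethanesulfonate (arm cis to C1 across ring B) | C1=CC[C@]2([C@H](CCCO)C(OS(=O)(=O)C(F)(F)F)=CC[C@]2(C)O)[C@@H]1O | intermediate
21 | (1R,5S,6S,10S)-10-[3-(tert-butyldiphenylsilyloxy)propyl]-1,6-dihydroxy-6-methylspiro[4.5]deca-2,8-dien-9-yl trifluoromethanesulfonate | C1=CC[C@]2([C@H](CCCO[Si](c4ccccc4)(c4ccccc4)C(C)(C)C)C(OS(=O)(=O)C(F)(F)F)=CC[C@]2(C)O)[C@@H]1O | intermediate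
22 | bromoacetal: 21 with C1–O–CH(OEt)–CH2Br | C1=CC[C@]2([C@H](CCCO[Si](c4ccccc4)(c4ccccc4)C(C)(C)C)C(OS(=O)(=O)C(F)(F)F)=CC[C@]2(C)O)[C@@H]1OC(OCC)CBr | intermediate
23 | cis-fused acetal: 2-ethoxytetrahydrofuran O(C1)–CH(OEt)–CH2–C2 fused at C1–C2 on the C10 face of ring A; C8=C9 enol triflate; C10 arm silyl ether; C6–OH | CCOC1C[C@@H]2CC[C@]3([C@H](CCCO[Si](c4ccccc4)(c4ccccc4)C(C)(C)C)C(OS(=O)(=O)C(F)(F)F)=CC[C@]3(C)O)[C@@H]2O1 | intermediate
24 | diene: 23 with isopropenyl at C9 (C8=C9–C(CH3)=CH2) | CCOC1C[C@@H]2CC[C@]3([C@H](CCCO[Si](c4ccccc4)(c4ccccc4)C(C)(C)C)C(C(C)=C)=CC[C@]3(C)O)[C@@H]2O1 | intermediate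
25 | allylboronate: C8H2, C9=C(CH3)CH2Bpin with CH2Bpin cis to C8 | CCOC1C[C@@H]2CC[C@]3([C@H](CCCO[Si](c4ccccc4)(c4ccccc4)C(C)(C)C)/C(=C(\C)CB5OC(C)(C)C(C)(C)O5)CC[C@]3(C)O)[C@@H]2O1 | intermediate
26 | exocyclic allylic alcohol: C9=C(CH3)CH2OH with CH2OH cis to C8 (E) | CCOC1C[C@@H]2CC[C@]3([C@H](CCCO[Si](c4ccccc4)(c4ccccc4)C(C)(C)C)/C(=C(\C)CO)CC[C@]3(C)O)[C@@H]2O1 | intermediate
27 | bis(silyl ether): tert-butyldiphenylsilyl ether of 26 | CCOC1C[C@@H]2CC[C@]3([C@H](CCCO[Si](c4ccccc4)(c4ccccc4)C(C)(C)C)/C(=C(\C)CO[Si](c4ccccc4)(c4ccccc4)C(C)(C)C)CC[C@]3(C)O)[C@@H]2O1 | intermediate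
28 | γ-lactone: 27 with C=O in place of CH(OEt) | O=C1C[C@@H]2CC[C@]3([C@H](CCCO[Si](c4ccccc4)(c4ccccc4)C(C)(C)C)/C(=C(\C)CO[Si](c4ccccc4)(c4ccccc4)C(C)(C)C)CC[C@]3(C)O)[C@@H]2O1 | intermediate
29 | α-(hydroxymethylene) lactone from 28 | O=C1C(=CO)[C@@H]2CC[C@]3([C@H](CCCO[Si](c4ccccc4)(c4ccccc4)C(C)(C)C)/C(=C(\C)CO[Si](c4ccccc4)(c4ccccc4)C(C)(C)C)CC[C@]3(C)O)[C@@H]2O1 | intermediate
30 | (Z)-enol triflate of 29, OTf cis to the lactone C=O | O=C1/C(=C\OS(=O)(=O)C(F)(F)F)[C@@H]2CC[C@]3([C@H](CCCO[Si](c4ccccc4)(c4ccccc4)C(C)(C)C)/C(=C(\C)CO[Si](c4ccccc4)(c4ccccc4)C(C)(C)C)CC[C@]3(C)O)[C@@H]2O1 | intermediate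
31 | 6-methylhept-5-en-2-one | CC(=O)CCC=C(C)C | starting material
32 | 6-methylhepta-1,5-dien-2-yl trifluoromethanesulfonate | C=C(CCC=C(C)C)OS(=O)(=O)C(F)(F)F | intermediate
33 | (E)-1,2-bis(tributylstannyl)ethene | CCCC[Sn](CCCC)(CCCC)/C=C/[Sn](CCCC)(CCCC)CCCC | starting material
34 | tributyl[(1E)-7-methyl-3-methylideneocta-1,6-dien-1-yl]stannane | CC(C)=CCCC(=C)/C=C/[Sn](CCCC)(CCCC)CCCC | intermediate
35 | (Z)-alkylidene lactone carrying the full triene | O=C1/C(=C\C=C\C(=C)CCC=C(C)C)[C@@H]2CC[C@]3([C@H](CCCO[Si](c4ccccc4)(c4ccccc4)C(C)(C)C)/C(=C(\C)CO[Si](c4ccccc4)(c4ccccc4)C(C)(C)C)CC[C@]3(C)O)[C@@H]2O1 | intermediate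
36 | diol: C1–OH and side-chain allylic CH2OH free, two silyl ethers | C=C(/C=C/C=C(\CO)[C@@H]1CC[C@]2([C@H](CCCO[Si](c4ccccc4)(c4ccccc4)C(C)(C)C)/C(=C(\C)CO[Si](c4ccccc4)(c4ccccc4)C(C)(C)C)CC[C@]2(C)O)[C@@H]1O)CCC=C(C)C | intermediate
37 | allylic monoacetate of 36 | C=C(/C=C/C=C(\COC(C)=O)[C@@H]1CC[C@]2([C@H](CCCO[Si](c4ccccc4)(c4ccccc4)C(C)(C)C)/C(=C(\C)CO[Si](c4ccccc4)(c4ccccc4)C(C)(C)C)CC[C@]2(C)O)[C@@H]1O)CCC=C(C)C | intermediate
38 | tetraol monoacetate: target with CH2OH in place of CHO | C=C(/C=C/C=C(\COC(C)=O)[C@@H]1CC[C@]2([C@H](CCCO)/C(=C(\C)CO)CC[C@]2(C)O)[C@@H]1O)CCC=C(C)C | intermediate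
39 | CNP0204268.1 | C=C(/C=C/C=C(\COC(C)=O)[C@@H]1CC[C@]2([C@H](CCCO)/C(=C(\C)C=O)CC[C@]2(C)O)[C@@H]1O)CCC=C(C)C | target

**Step count**

Total: 29 steps. Longest linear sequence: 27 steps (steps 1–22 and 25–29, from 1); steps 23 and 24 make stannane 34.

**Steps most likely to fail**

Step 11. The seven-membered ring closure may be slower than intermolecular conjugate addition of the more abundant C8 enolate, and the equilibrating base may re-enolise the product and erode the configuration at C10. The fallback replaces the reversible Michael closure by an irreversible six-membered enolate alkylation on a substrate in which C8 is blocked; it sets out from 14 and returns at 20. The C1 hydroxyl of 14 would be converted with N-iodosuccinimide and ethyl vinyl ether into the iodoacetal F1, and the silyl ether removed with Bu4NF to give the alcohol F2. Oxidation–dehydrogenation with IBX would give the C7=C8 enone F3 (only C7–C8 can be dehydrogenated, C5 being quaternary). LiN(SiMe3)2 at −78 °C would then generate the only possible enolate (C10), which should displace iodide in a 6-exo-tet alkylation on the C1 side of ring B to give the tricyclic acetal F4. Conjugate reduction with LiBH(s-Bu)3 and trapping with PhNTf2 would give the C8=C9 enol triflate F5. Mild aqueous acid would open the acetal to the lactol F6, Wittig methylenation (Ph3P=CH2) would give the C10-allyl diol F7, and hydroboration of the terminal alkene with 9-BBN followed by buffered oxidation would give 20.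

Step 18. The crowded 1,2,3-trisubstituted diene may fail to bind zerovalent nickel in its s-cis form, or boron may be delivered to C8 instead of the terminal carbon.

Step 22. The lithium chelate may open before triflation, so that enolate geometry is lost and the E triflate, hence the wrong alkylidene isomer, is carried forward. The fallback forms the alkene by carbonyl olefination instead of cross-coupling; it sets out from 28 and returns at 35. The lactone enolate of 28 (LiN(i-Pr)2) would be phosphorylated with bis(2,2,2-trifluoroethyl) phosphorochloridate and rearranged with further base to the α-phosphono lactone F8. Heck reaction of 32 with acrolein (Pd(OAc)2, Et3N, DMF) would give the dienal F9. A Z-selective Horner–Wadsworth–Emmons reaction of the Still–Gennari type (KN(SiMe3)2, 18-crown-6, THF, −78 °C) between F8 and F9 should give 35.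

**Further compounds**

F1 | step 11 | iodoacetal: 14 with C1–O–CH(OEt)–CH2I | C1=CC[C@]2(C[C@H](O[Si](C)(C)C(C)(C)C)CC[C@]2(C)O)[C@@H]1OC(OCC)CI
F2 | step 11 | alcohol: F1 with free C9–OH | C1=CC[C@]2(C[C@H](O)CC[C@]2(C)O)[C@@H]1OC(OCC)CI
F3 | step 11 | enone: C7=C8–C9=O iodoacetal | C1=CC[C@]2(CC(=O)C=C[C@]2(C)O)[C@@H]1OC(OCC)CI
F4 | step 11 | tricyclic acetal: ring O(C1)–CH(OEt)–CH2–C10, CH2 cis to C1 across ring B, C7=C8–C9=O | C1=CC[C@]2([C@H](CC(OCC)O3)C(=O)C=C[C@]2(C)O)[C@@H]13
F5 | step 11 | enol triflate: F4 after conjugate reduction, C8=C9–OTf | C1=CC[C@]2([C@H](CC(OCC)O3)C(OS(=O)(=O)C(F)(F)F)=CC[C@]2(C)O)[C@@H]13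
F6 | step 11 | lactol: F5 with OH in place of OEt | C1=CC[C@]2([C@H](CC(O)O3)C(OS(=O)(=O)C(F)(F)F)=CC[C@]2(C)O)[C@@H]13
F7 | step 11 | C10-allyl diol: 1,6-dihydroxy-6-methyl-10-(prop-2-en-1-yl)spiro[4.5]deca-2,8-dien-9-yl trifluoromethanesulfonate | C1=CC[C@]2([C@H](CC=C)C(OS(=O)(=O)C(F)(F)F)=CC[C@]2(C)O)[C@@H]1O
F8 | step 22 | α-phosphono lactone: 28 with P(O)(OCH2CF3)2 on the lactone α-carbon | O=C1C(P(=O)(OCC(F)(F)F)OCC(F)(F)F)[C@@H]2CC[C@]3([C@H](CCCO[Si](c4ccccc4)(c4ccccc4)C(C)(C)C)/C(=C(\C)CO[Si](c4ccccc4)(c4ccccc4)C(C)(C)C)CC[C@]3(C)O)[C@@H]2O1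
F9 | step 22 | (2E)-8-methyl-4-methylidenenona-2,7-dienal | CC(C)=CCCC(=C)/C=C/C=O
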